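# Proposed total synthesis of sideroxylonal A (24) by twofold benzannulation of an acyclic bis(siloxyalkyne)

## The problem

Sideroxylonal A (24) is a 2-aryl-3,4-dihydro-2H-chromene in which the benzo ring (ring A) and the C2 aryl group (ring B) are the same fully substituted phloroglucinol. Each ring carries two formyl groups, so the molecule holds four aldehydes and five free phenols around a small lipophilic core. The pyran ring has three contiguous stereocentres, C2 (R, aryl), C3 (R, isopropyl) and C4 (S, isobutyl), 2,3-trans and 3,4-cis. C3 and C4 are all-carbon centres with no handle for later correction and must be set absolutely and early. C2 is a benzylic ether carbon bonded to O1 and to an electron-rich arene; it ionises readily, so it can be left to the end and placed trans to the C3 isopropyl group under control by C3 and C4. The same lability is the main hazard: acid, Lewis acid or an ortho phenoxide can open O1–C2 to a stabilised cation or ortho-quinone methide, and loss of H3 from that species would erase C3. The salicylaldehyde-type formyl groups and the polyphenol tolerate bases, nucleophiles and redox reagents poorly, which argues for installing the aldehydes last and for few phenol protecting groups. The enabling feature is that C4a of ring A (flanked by oxygen-bearing C5 and C8a) is bonded to C4, and C1' of ring B (flanked by oxygen-bearing C2' and C6') is bonded to C2, each with a third oxygen para. This is the pattern left when a siloxyalkyne is annulated with an alkoxy-substituted vinylketene, so both rings can be grown at once from two alkynes on an acyclic C2–C3–C4 unit, and the equivalence of the two ortho oxygens in each ring removes any regiochemical question in the O1–C2 closure and in the formylation.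

## Retrosynthesis

**24 ⇒ 23 ⇒ 22 (aldehydes and ethers last).** The two O–ethyl bonds and then the four aryl–CHO bonds are removed first. Carrying formyl groups through the ring-forming chemistry would expose them to organolithium reagents and heat, and would deactivate the rings whose electron richness drives the O1–C2 closure. In 22 the only free aromatic positions are C6, C8, C3' and C5', all flanked by oxygen, so the forward reaction is an exhaustive electrophilic formylation that cannot give regioisomers. In 23 each ethyl ether lies between two formyl groups, the best case for chelation-assisted cleavage. Compound 22 has lost four carbons and every carbonyl group.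

**22 ⇒ 21 ⇒ 20 (O1–C2).** The O1–C2 bond is cut next, with the silyl groups restored. Cutting O1–C8a instead would need an aryl C–O coupling on a hexasubstituted ring, and cutting C4–C4a would need a Friedel–Crafts alkylation at a hindered secondary carbon without stereocontrol. The chosen cut uses the natural polarity: C2 next to the trioxygenated ring B is a latent benzylic cation, and the ring A phenol is a nucleophile held at the right distance. The precursor 20 is acyclic between the two rings and carries C2 as a methyl ether of either configuration. The forward step must ionise under mild acid, close the ring faster than H3 is lost, and give the 2,3-trans isomer. That isomer is the chair-like kinetic preference (aryl and isopropyl equatorial, isobutyl pseudoaxial) and, because the closure is reversible, also the thermodynamic one.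

**20 ⇒ 19 + two molecules of 4 (key disconnection).** Each phloroglucinol ring is cut along two C–C bonds: the bond from the ipso carbon to the phenol-bearing ortho carbon, and the bond from the siloxy-bearing ortho carbon to its CH neighbour. In net terms each alkyne of 19 is inserted into the C1–C2 bond of a cyclobutenone 4. The neighbouring cuts, aryl–C4 and aryl–C2, would require a 2,6-dioxygenated aryl nucleophile to attack a secondary carbon beside a branched centre with stereocontrol, and would treat the two rings by different chemistry. The benzannulation turns the problem into placing two alkynes on a three-carbon chain; its regiochemistry is inherent, it runs under neutral conditions, and both rings emerge with the same OH/OSi/OEt pattern. Compound 19 has no rings at all. The forward step must consume both alkynes and leave the two stereocentres and the methyl ether untouched.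

**19 ⇒ 18 ⇒ 17 (O–C(sp) bonds).** The siloxyalkynes are traced to the terminal diyne 17 through the dilithium bis(ynolate) 18. The alternative ynolate source, Kowalski homologation of esters, would need a 2,3,4-trisubstituted glutarate with two hindered α-branched esters and a substrate-controlled α-alkylation of uncertain selectivity. The alkyne route needs only aldehyde chemistry. The forward step must oxidise both acetylides and silylate on oxygen.

**17 ⇒ 16 ⇒ 15 (C2–alkyne bond).** The O–methyl bond and the bond between the future C2 and its alkyne are cut, leading to the alkynyl aldehyde 15 and an acetylide. The new carbinol centre needs no control because it is ionised later, which is why a plain Grignard addition suffices.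

**15 ⇒ 14 ⇒ 13 ⇒ 12 (terminus differentiation).** The terminal alkyne carbon on the C4 side is removed (one-carbon homologation of an aldehyde), and both chain ends are traced to the single cis-disubstituted γ-lactone 12. In 12 the carbonyl end (future C4a side) and the CH2O end (future C2) are differentiated by oxidation level. A 2,3-disubstituted succinaldehyde or butane-1,4-diol would be nearly symmetric, hard to differentiate and prone to epimerisation.

**12 ⇒ 11 ⇒ 10 ⇒ 9 + 6 (C3–C4 bond).** The lactone is opened to the succinate 10, which is cut between the two stereocentres into the enolate of imide 9 and the α-triflyloxy ester 6. Setting one centre after the other by substrate control (alkylating a butyrolactone or a 3-isopropylglutarate) would tend to deliver the trans lactone, that is the wrong 3,4-relationship. Here each centre has its own source of chirality: the oxazolidinone for C3 and L-leucic acid, with inversion, for C4. The forward step asks a hindered enolate to perform an SN2 displacement at a secondary carbon, which the adjacent ester carbonyl makes feasible.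

**9 ⇒ 7 + 8; 6 ⇒ 5; 4 ⇒ 1 + 2 (via 3).** The remaining cuts are an N-acylation, an O-sulfonylation and a ketene–ynol ether cycloaddition, all from commercial materials.

## Roads not taken

**Alternative 1:** Aryne–enone annulation. The cut removes O1–C8a, C4–C4a and O1–C2 at once: ring A arrives as 3,5-dimethoxybenzyne A3 and everything else as the aryl enone A2. In the forward step the carbonyl oxygen of A2 adds to the aryne carbon remote from the flanking methoxy group, the aryl anion closes on the carbonyl carbon to a benzoxete, this opens to an ortho-quinone methide, and oxa-6π electrocyclisation gives the 2H-chromene A1.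
- Merits: three bonds and the pyran ring form in one operation, A2 is one aldol condensation away from commodity chemicals, and the whole carbon skeleton is reached in about two steps, against twelve in the chosen plan.
- Weak points: A1 has a tetrasubstituted C3=C4 alkene and is racemic at C2, so all three stereocentres are still open. Hydrogenation of this shielded alkene would add cis (good for 3,4-cis) but from the face opposite the C2 aryl, giving the 2,3-cis isomer and requiring C2 epimerisation. No dependable enantioselective hydrogenation exists for such an alkene. The aryne–carbonyl step on a hindered conjugated ketone competes with ene and [4+2] pathways. Five methyl ethers would have to be cleaved beside four aldehydes.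
- Comparison: in step economy Alternative 1 is clearly better. The chosen plan sets against it that C3 and C4 are fixed absolutely before any ring exists and only the self-correcting C2 is left to the end.

**Alternative 2:** Aminocatalytic phloroglucinol–enal annulation. The cut removes C4–C4a and O1–C2 (C2 as a lactol carbon). In the forward step phloroglucinol A6 adds through carbon to C4 of the enal A5 held as a chiral iminium ion, the enamine is protonated at C3, and the phenol closes on the aldehyde carbon to the lactol A4. Ring B would then be attached by arylation of the derived oxocarbenium ion trans to the isopropyl group.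
- Merits: A5 is the self-condensation dimer of isovaleraldehyde and A6 is a commodity; one catalytic step builds ring A, the pyran ring and C4; no protecting groups are needed. If it delivered 3,4-cis material of high enantiopurity it would be about half as long as the chosen route.
- Weak points: α-branched β-alkyl enals are poor substrates for iminium catalysis. C3 is set only by protonation and stays epimerisable through ring–chain tautomerism of the lactol, so the 3,4-cis relationship is not secured. Phloroglucinol can react more than once. Ring B and four formyl groups still have to be added.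
- Comparison: shorter, but stereochemically insecure at exactly the centre that cannot be repaired. The chosen plan sets both centres by reactions with an established stereochemical course (auxiliary-directed enolate alkylation, SN2 inversion).

**Alternative 3:** Prins cyclisation. The cut removes O1–C2 and C2–C3, inserting the aldehyde carbon of 2,4,6-trimethoxybenzaldehyde A9 between the phenol oxygen and the prenyl-type alkene of phenol A8. In the forward step a Lewis acid forms the aryloxocarbenium ion, the alkene attacks, and the tertiary cation loses a proton to give A7 with an isopropenyl group, 2,3-trans and 3,4-cis through a chair with the isobutyl group pseudoaxial.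
- Merits: ring B comes from a catalogue aldehyde, and the C4 centre controls C2 and C3 in one well-behaved step. This key step is better precedented than the one chosen here, and that must be conceded.
- Weak points: the benzylic C4 centre on a fully substituted arene must first be made enantioselectively. Bromine blocking groups are needed on ring A and must later be exchanged for formyl groups by twofold halogen–metal exchange, while ring B is formylated separately. Hydrogenation of the isopropenyl group beside aryl bromides risks hydrodebromination. Five methyl ethers remain to be cleaved.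
- Comparison: similar length, safer key step. The chosen plan sets against it the identical treatment of both rings (formed, formylated and deprotected by the same operations, no blocking groups, only two ethers to cleave) and chiral-pool and auxiliary control of C3 and C4.

Key step: step 12

## Route

Remark on the chemistry: the carbon that becomes C2 is carried as an epimeric mixture in 16, 17, 19 and 20 (and 13 as an anomeric mixture), because this centre is ionised and reset in step 13.

Step 1
Reactants: 1 ethoxyacetylene; 2 acetyl chloride
Product: 4 3-ethoxycyclobut-2-en-1-one, via ketene 3 (not isolated)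
Conditions: Et3N, CH2Cl2, 0 °C → rt, slow addition of 2
Reagents that add atoms: none
Why: Ketene–ynol ether [2+2] cycloaddition: Et3N dehydrochlorinates 2 to ketene 3, whose carbonyl carbon bonds to the nucleophilic CH carbon of 1, placing the ethoxy group at C3 of the cyclobutenone; slow addition keeps the ketene concentration low and limits dimerisation.

Step 2
Reactants: 5 methyl (2S)-2-hydroxy-4-methylpentanoate (methyl L-leucate)
Product: 6 methyl (2S)-4-methyl-2-[(trifluoromethanesulfonyl)oxy]pentanoate
Conditions: Tf2O, 2,6-lutidine, CH2Cl2, −78 → 0 °C
Reagents that add atoms: trifluoromethanesulfonic anhydride, O=S(=O)(OS(=O)(=O)C(F)(F)F)C(F)(F)F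
Why: O-Sulfonylation of a secondary alcohol; no bond to the stereocentre is broken, so the (S) configuration is retained, and 6 is used at once because α-triflyloxy esters are reactive alkylating agents.

Step 3
Reactants: 7 (4S)-4-benzyl-1,3-oxazolidin-2-one; 8 3-methylbutanoyl chloride
Product: 9 (4S)-4-benzyl-3-(3-methylbutanoyl)-1,3-oxazolidin-2-one
Conditions: n-BuLi, THF, −78 °C; then 8, −78 → 0 °C
Reagents that add atoms: none
Why: N-Acylation of the lithiated oxazolidinone, the standard entry to an Evans imide.

Step 4
Reactants: 9 (4S)-4-benzyl-3-(3-methylbutanoyl)-1,3-oxazolidin-2-one; 6 methyl (2S)-4-methyl-2-[(trifluoromethanesulfonyl)oxy]pentanoate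
Product: 10 methyl (2S,3R)-3-[(4S)-4-benzyl-2-oxo-1,3-oxazolidine-3-carbonyl]-4-methyl-2-(2-methylpropyl)pentanoate
Conditions: NaN(SiMe3)2, THF, −78 °C; then 6, −78 → −30 °C
Reagents that add atoms: none
Why: Evans enolate alkylation with an α-triflyloxy ester: the chelated (Z)-sodium enolate is attacked on the face away from the benzyl group, which sets the isopropyl-bearing carbon (future C3) as R, and the triflate is displaced by SN2 with inversion, which sets the isobutyl-bearing carbon (future C4) as S (the descriptor stays S because the priorities change); the adjacent ester carbonyl favours substitution over elimination.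

Step 5
Reactants: 10 methyl (2S,3R)-3-[(4S)-4-benzyl-2-oxo-1,3-oxazolidine-3-carbonyl]-4-methyl-2-(2-methylpropyl)pentanoate
Product: 12 (3S,4R)-3-(2-methylpropyl)-4-(propan-2-yl)oxolan-2-one, via hydroxy ester 11 (not isolated)
Conditions: NaBH4, THF/H2O, 0 °C → rt; then TsOH·H2O (cat.), CH2Cl2, rt
Reagents that add atoms: none
Why: Borohydride reduction of the N-acyloxazolidinone to the primary alcohol with release of the auxiliary (the methyl ester is inert to NaBH4 here), then acid-catalysed lactonisation of the γ-hydroxy ester; no stereocentre is touched, so the lactone is cis.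

Step 6
Reactants: 12 (3S,4R)-3-(2-methylpropyl)-4-(propan-2-yl)oxolan-2-one
Product: 13 (3S,4R)-3-(2-methylpropyl)-4-(propan-2-yl)oxolan-2-ol (anomeric mixture)
Conditions: i-Bu2AlH, CH2Cl2, −78 °C
Reagents that add atoms: none
Why: Partial reduction of a γ-lactone to the lactol at low temperature, a standard aluminium hydride reduction.

Step 7
Reactants: 13 (3S,4R)-3-(2-methylpropyl)-4-(propan-2-yl)oxolan-2-ol
Product: 14 (2R,3S)-3-(2-methylpropyl)-2-(propan-2-yl)pent-4-yn-1-ol
Conditions: dimethyl (1-diazo-2-oxopropyl)phosphonate, K2CO3, MeOH, 0 °C → rt
Reagents that add atoms: dimethyl (1-diazo-2-oxopropyl)phosphonate, COP(=O)(OC)C(=[N+]=[N-])C(C)=O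
Why: Ohira–Bestmann (Seyferth–Gilbert) homologation of the open hydroxy aldehyde form of the lactol: the diazophosphonate anion adds, dimethyl phosphate is lost and the alkylidene carbene gives the terminal alkyne by 1,2-hydrogen shift; the mild carbonate base is chosen to keep the α-stereocentre intact.

Step 8
Reactants: 14 (2R,3S)-3-(2-methylpropyl)-2-(propan-2-yl)pent-4-yn-1-ol
Product: 15 (2R,3S)-3-(2-methylpropyl)-2-(propan-2-yl)pent-4-ynal
Conditions: DMP, NaHCO3, CH2Cl2, 0 °C → rt
Reagents that add atoms: none
Why: Dess–Martin oxidation of a primary alcohol under buffered, non-epimerising conditions; the α-branched aldehyde is used directly.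

Step 9
Reactants: 15 (2R,3S)-3-(2-methylpropyl)-2-(propan-2-yl)pent-4-ynal
Product: 16 (4R,5S)-5-(2-methylpropyl)-4-(propan-2-yl)hepta-1,6-diyn-3-ol (C3 epimers)
Conditions: HC≡CMgBr, THF, −78 → 0 °C; then aq. NH4Cl
Reagents that add atoms: ethynylmagnesium bromide, C#C[Mg]Br
Why: Grignard addition of an acetylide to an aldehyde; the carbinol centre forms as a mixture, which is accepted because this carbon is ionised and reset in step 13.

Step 10
Reactants: 16 (4R,5S)-5-(2-methylpropyl)-4-(propan-2-yl)hepta-1,6-diyn-3-ol
Product: 17 (4R,5S)-3-methoxy-5-(2-methylpropyl)-4-(propan-2-yl)hepta-1,6-diyne (C3 epimers)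
Conditions: NaH, MeI, THF, 0 °C → rt
Reagents that add atoms: iodomethane, CI
Why: Williamson etherification of the secondary propargylic alkoxide; NaH deprotonates the alcohol far faster than the terminal alkynes at 0 °C, so methylation occurs on oxygen.

Step 11
Reactants: 17 (4R,5S)-3-methoxy-5-(2-methylpropyl)-4-(propan-2-yl)hepta-1,6-diyne
Product: 19 (4R,5S)-3-methoxy-5-(2-methylpropyl)-4-(propan-2-yl)-1,7-bis{[tri(propan-2-yl)silyl]oxy}hepta-1,6-diyne (C3 epimers), via dilithium bis(ynolate) 18 (not isolated)
Conditions: n-BuLi, THF, −78 °C; LiOOt-Bu (from t-BuOOH and LiN(SiMe3)2), −78 → 0 °C; then i-Pr3SiOTf, −78 °C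
Reagents that add atoms: tert-butyl hydroperoxide (as its lithium salt), CC(C)(C)OO; triisopropylsilyl trifluoromethanesulfonate, CC(C)[Si](C(C)C)(C(C)C)OS(=O)(=O)C(F)(F)F
Why: Oxidation of lithium acetylides by the electrophilic oxygen of lithium tert-butyl peroxide gives lithium ynolates, and the bulky silyl triflate traps them on oxygen (small silyl groups go to carbon and give silylketenes); this is the established route from terminal alkynes to triisopropylsilyl ynol ethers, run here at both termini.

Step 12
Reactants: 19 (4R,5S)-3-methoxy-5-(2-methylpropyl)-4-(propan-2-yl)-1,7-bis{[tri(propan-2-yl)silyl]oxy}hepta-1,6-diyne; 4 3-ethoxycyclobut-2-en-1-one (2.5–3 equiv)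
Product: 20 5-ethoxy-2-[(2R,3S)-3-{4-ethoxy-2-hydroxy-6-[tri(propan-2-yl)silyloxy]phenyl}-1-methoxy-5-methyl-2-(propan-2-yl)hexyl]-3-[tri(propan-2-yl)silyloxy]phenol (epimers at the methoxy carbon)
Conditions: toluene, 80 → 110 °C, sealed tube
Reagents that add atoms: none
Why: Danheiser benzannulation, run twice on one substrate. On heating, 4 opens by 4π electrocyclic ring opening to (1-ethoxyvinyl)ketene, the chain-bearing alkyne carbon of 19 adds to the ketene carbonyl carbon in a regioselective [2+2] cycloaddition (four-membered ring closure), the resulting 2-alkyl-3-siloxy-4-(1-ethoxyvinyl)cyclobutenone opens again by 4π electrocyclic reaction to a dienylketene, and each benzene ring then closes by 6π electrocyclisation between the ketene carbon and the vinyl CH2, followed by tautomerisation to the phenol. The closest known reaction type is the benzannulation of cyclobutenones with triisopropylsiloxyalkynes to 2-substituted resorcinol monosilyl ethers; the ethoxy substituent on the cyclobutenone and the twofold use are extensions of it. Four C–C bonds and two aromatic rings form; the former ketene carbonyl becomes the free phenol ortho to the chain, the siloxy group lies on the other ortho carbon and the ethoxy group para, leaving two CH positions per ring. No stereocentre is created: the future C3 and C4 are spectators under neutral thermal conditions and both epimers at the methoxy carbon carry on. The selectivity needed is the regiochemistry of the ketene–alkyne [2+2] step, secured by the polarisation of the siloxyalkyne (nucleophilic at the carbon remote from oxygen) and of the ketene (electrophilic at the carbonyl carbon). An excess of 4 is used so that both alkynes are consumed and any vinylketene lost to O-acylation of the phenols formed is replaced.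

Step 13
Reactants: 20 5-ethoxy-2-[(2R,3S)-3-{4-ethoxy-2-hydroxy-6-[tri(propan-2-yl)silyloxy]phenyl}-1-methoxy-5-methyl-2-(propan-2-yl)hexyl]-3-[tri(propan-2-yl)silyloxy]phenol
Product: 22 5-ethoxy-2-[(2R,3R,4S)-7-ethoxy-5-hydroxy-4-(2-methylpropyl)-3-(propan-2-yl)-3,4-dihydro-2H-chromen-2-yl]benzene-1,3-diol, via silylated chroman 21 (not isolated)
Conditions: CSA (cat.), CH2Cl2, 0 °C → rt; then Bu4NF, THF, 0 °C
Reagents that add atoms: none
Why: Acid-catalysed flavan-type cycloetherification: the benzylic methyl ether, activated by the trioxygenated ring B, ionises and the free ring A phenol closes the six-membered ring at C2; C2 is set trans to the isopropyl group because the chair-like closure places aryl and isopropyl equatorial (isobutyl pseudoaxial) and reversible ionisation lets the same isomer accumulate thermodynamically; fluoride then cleaves both aryl silyl ethers.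

Step 14
Reactants: 22 5-ethoxy-2-[(2R,3R,4S)-7-ethoxy-5-hydroxy-4-(2-methylpropyl)-3-(propan-2-yl)-3,4-dihydro-2H-chromen-2-yl]benzene-1,3-diol
Product: 23 (2R,3R,4S)-7-ethoxy-2-(4-ethoxy-3,5-diformyl-2,6-dihydroxyphenyl)-5-hydroxy-4-(2-methylpropyl)-3-(propan-2-yl)-3,4-dihydro-2H-chromene-6,8-dicarbaldehyde
Conditions: Cl2CHOMe (excess), TiCl4, CH2Cl2, −78 → 0 °C; then aq. HCl
Reagents that add atoms: dichloromethyl methyl ether, COC(Cl)Cl; water, O
Why: Rieche formylation: C6, C8, C3' and C5' are the only free ring positions and each is ortho or para to three oxygen substituents, so exhaustive electrophilic formylation by the TiCl4-activated dichloromethyl ether, assisted by titanium phenoxide formation, can give only one tetra-aldehyde after hydrolysis.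

Step 15
Reactants: 23 (2R,3R,4S)-7-ethoxy-2-(4-ethoxy-3,5-diformyl-2,6-dihydroxyphenyl)-5-hydroxy-4-(2-methylpropyl)-3-(propan-2-yl)-3,4-dihydro-2H-chromene-6,8-dicarbaldehyde
Product: 24 sideroxylonal A, (2R,3R,4S)-2-(3,5-diformyl-2,4,6-trihydroxyphenyl)-5,7-dihydroxy-4-(2-methylpropyl)-3-(propan-2-yl)-3,4-dihydro-2H-chromene-6,8-dicarbaldehyde
Conditions: BCl3, CH2Cl2, −78 → 0 °C; then H2O
Reagents that add atoms: none
Why: Chelation-assisted Lewis acid dealkylation: each ethoxy group lies between two formyl groups, so BCl3 binds between ether and carbonyl oxygen and chloride removes the ethyl group at low temperature, while the phenols are held as borates and the aldehydes survive.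

## Compound list

1 | ethoxyacetylene | CCOC#C | starting material
2 | acetyl chloride | CC(=O)Cl | starting material
3 | ketene | C=C=O | intermediate
4 | 3-ethoxycyclobut-2-en-1-one | CCOC1=CC(=O)C1 | intermediate
5 | methyl (2S)-2-hydroxy-4-methylpentanoate | CC(C)C[C@H](O)C(=O)OC | starting material
6 | methyl (2S)-4-methyl-2-[(trifluoromethanesulfonyl)oxy]pentanoate | CC(C)C[C@H](OS(=O)(=O)C(F)(F)F)C(=O)OC | intermediate
7 | (4S)-4-benzyl-1,3-oxazolidin-2-one | O=C1N[C@@H](Cc2ccccc2)CO1 | starting material
8 | 3-methylbutanoyl chloride | CC(C)CC(=O)Cl | starting material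
9 | (4S)-4-benzyl-3-(3-methylbutanoyl)-1,3-oxazolidin-2-one | CC(C)CC(=O)N1[C@@H](Cc2ccccc2)COC1=O | intermediate
10 | methyl (2S,3R)-3-[(4S)-4-benzyl-2-oxo-1,3-oxazolidine-3-carbonyl]-4-methyl-2-(2-methylpropyl)pentanoate | CC(C)C[C@H](C(=O)OC)[C@@H](C(C)C)C(=O)N1[C@@H](Cc2ccccc2)COC1=O | intermediate
11 | methyl (2S,3R)-3-(hydroxymethyl)-4-methyl-2-(2-methylpropyl)pentanoate | CC(C)C[C@H](C(=O)OC)[C@@H](C(C)C)CO | intermediate
12 | (3S,4R)-3-(2-methylpropyl)-4-(propan-2-yl)oxolan-2-one (cis) | CC(C)C[C@H](C1=O)[C@@H](C(C)C)CO1 | intermediate
13 | (3S,4R)-3-(2-methylpropyl)-4-(propan-2-yl)oxolan-2-ol (anomeric mixture) | CC(C)C[C@H](C1O)[C@@H](C(C)C)CO1 | intermediate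
14 | (2R,3S)-3-(2-methylpropyl)-2-(propan-2-yl)pent-4-yn-1-ol | CC(C)C[C@H](C#C)[C@@H](C(C)C)CO | intermediate
15 | (2R,3S)-3-(2-methylpropyl)-2-(propan-2-yl)pent-4-ynal | CC(C)C[C@H](C#C)[C@@H](C(C)C)C=O | intermediate
16 | (4R,5S)-5-(2-methylpropyl)-4-(propan-2-yl)hepta-1,6-diyn-3-ol (C3 epimers) | CC(C)C[C@H](C#C)[C@@H](C(C)C)C(O)C#C | intermediate
17 | (4R,5S)-3-methoxy-5-(2-methylpropyl)-4-(propan-2-yl)hepta-1,6-diyne (C3 epimers) | CC(C)C[C@H](C#C)[C@@H](C(C)C)C(OC)C#C | intermediate
18 | dilithium (4R,5S)-3-methoxy-5-(2-methylpropyl)-4-(propan-2-yl)hepta-1,6-diyne-1,7-bis(olate) | CC(C)C[C@H](C#C[O-])[C@@H](C(C)C)C(OC)C#C[O-].[Li+].[Li+] | intermediate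
19 | (4R,5S)-3-methoxy-5-(2-methylpropyl)-4-(propan-2-yl)-1,7-bis{[tri(propan-2-yl)silyl]oxy}hepta-1,6-diyne (C3 epimers) | CC(C)C[C@H](C#CO[Si](C(C)C)(C(C)C)C(C)C)[C@@H](C(C)C)C(OC)C#CO[Si](C(C)C)(C(C)C)C(C)C | intermediate
20 | 5-ethoxy-2-[(2R,3S)-3-{4-ethoxy-2-hydroxy-6-[tri(propan-2-yl)silyloxy]phenyl}-1-methoxy-5-methyl-2-(propan-2-yl)hexyl]-3-[tri(propan-2-yl)silyloxy]phenol (epimers at the methoxy carbon) | CC(C)C[C@H](c1c(O)cc(OCC)cc1O[Si](C(C)C)(C(C)C)C(C)C)[C@@H](C(C)C)C(OC)c1c(O)cc(OCC)cc1O[Si](C(C)C)(C(C)C)C(C)C | intermediate
21 | 5-ethoxy-2-[(2R,3R,4S)-7-ethoxy-4-(2-methylpropyl)-3-(propan-2-yl)-5-[tri(propan-2-yl)silyloxy]-3,4-dihydro-2H-chromen-2-yl]-3-[tri(propan-2-yl)silyloxy]phenol | CC(C)C[C@@H]1c2c(O[Si](C(C)C)(C(C)C)C(C)C)cc(OCC)cc2O[C@@H](c2c(O)cc(OCC)cc2O[Si](C(C)C)(C(C)C)C(C)C)[C@@H]1C(C)C | intermediate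
22 | 5-ethoxy-2-[(2R,3R,4S)-7-ethoxy-5-hydroxy-4-(2-methylpropyl)-3-(propan-2-yl)-3,4-dihydro-2H-chromen-2-yl]benzene-1,3-diol | CC(C)C[C@@H]1c2c(O)cc(OCC)cc2O[C@@H](c2c(O)cc(OCC)cc2O)[C@@H]1C(C)C | intermediate
23 | (2R,3R,4S)-7-ethoxy-2-(4-ethoxy-3,5-diformyl-2,6-dihydroxyphenyl)-5-hydroxy-4-(2-methylpropyl)-3-(propan-2-yl)-3,4-dihydro-2H-chromene-6,8-dicarbaldehyde | CC(C)C[C@@H]1c2c(O)c(C=O)c(OCC)c(C=O)c2O[C@@H](c2c(O)c(C=O)c(OCC)c(C=O)c2O)[C@@H]1C(C)C | intermediate
24 | sideroxylonal A | CC(C)C[C@@H]1c2c(O)c(C=O)c(O)c(C=O)c2O[C@@H](c2c(O)c(C=O)c(O)c(C=O)c2O)[C@@H]1C(C)C | target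

## Step count and least certain steps

Total: 15 steps. Longest linear sequence: 13 steps (steps 3–15, from 7 and 8); steps 1 and 2 are side branches.

**Step 12 (key step).** The cyclobutenone is a vinylogous ester, so its ring opening may be slow and the alkoxy-substituted vinylketene less electrophilic than the alkyl-substituted ones normally used. Over a long heating period the siloxyalkynes can decay by silyl migration to silylketenes, the second annulation can stall at the mono-arene stage, the phenols formed can be acylated by the ketene, and the ortho-hydroxybenzyl methyl ether can lose methanol prematurely. Fallback: the photochemical (second-generation) form of the same annulation, setting out from 19 and returning at 20. α-Lithiated ethyl vinyl ether is acylated with N-methoxy-N-methylacetamide to 3-ethoxybut-3-en-2-one F1, which is converted by detrifluoroacetylative diazo transfer into 1-diazo-3-ethoxybut-3-en-2-one F2. Irradiation of F2 with 19 at room temperature gives the same (1-ethoxyvinyl)ketene by photochemical Wolff rearrangement, and brief warming completes the cascade to 20.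

**Step 4.** The α-isopropyl enolate is hindered and may act as a base, eliminating the triflate to the unsaturated ester; a slow substitution also gives the sodium enolate time to decompose, and a mismatched pairing of auxiliary and triflate would erode selectivity. Fallback, setting out from 9 and returning at 12, with C4 set on a ring instead:
- 9 is alkylated (NaN(SiMe3)2, tert-butyl bromoacetate) to tert-butyl (3S)-3-[(4S)-4-benzyl-2-oxo-1,3-oxazolidine-3-carbonyl]-4-methylpentanoate F3.
- NaBH4 gives tert-butyl (3S)-3-(hydroxymethyl)-4-methylpentanoate F4, and CF3CO2H closes it to (4S)-4-(propan-2-yl)oxolan-2-one F5.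
- The lactone enolate (LiN(i-Pr)2) is alkylated with 3-bromo-2-methylpropene anti to the isopropyl group to give (3R,4R)-3-(2-methylprop-2-en-1-yl)-4-(propan-2-yl)oxolan-2-one F6.
- Re-enolisation and kinetic protonation with a bulky phenol from the face opposite the isopropyl group gives the cis lactone (3S,4R)-3-(2-methylprop-2-en-1-yl)-4-(propan-2-yl)oxolan-2-one F7.
- Hydrogenation over Pd/C gives 12.

**Step 11.** Oxidation may stop after one terminus, the ynolate next to the methoxy-bearing carbon may lose methoxide, and silylation may go partly to carbon or be lost to hydrolysis on work-up. Fallback through electrophilic alkyne chemistry, setting out from 17 and returning at 19 through 18. PhI(OH)OTs converts 17 into [(4R,5S)-3-methoxy-5-(2-methylpropyl)-4-(propan-2-yl)hepta-1,6-diyne-1,7-diyl]bis(phenyliodonium) bis(4-methylbenzenesulfonate) F8. Catalytic CuOTf in MeCN rearranges it to (4R,5S)-3-methoxy-5-(2-methylpropyl)-4-(propan-2-yl)hepta-1,6-diyne-1,7-diyl bis(4-methylbenzenesulfonate) F9. MeLi attacks sulfur and releases 18, which is silylated as before to 19.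

**Step 14.** The second formyl group on each ring enters an already deactivated ring, so formylation may stop short of four. TiCl4 may also ionise O1–C2, and loss of H3 from the open cation would scramble C3. Fallback, from 22 to 23: fourfold Vilsmeier–Haack formylation (POCl3, DMF, then aqueous NaOAc), which uses a chloroiminium electrophile and no strong Lewis acid; no new compound arises on this path (F0).

**Step 15.** BCl3 chelated between O1 and the C8 formyl group may open or epimerise the O1–C2 bond, and ethyl cleavage may be incomplete. Fallback by changing the order, setting out from 22 and ending at 24. The two ethyl ethers of 22 are cleaved first with BBr3 to (2R,3R,4S)-4-(2-methylpropyl)-3-(propan-2-yl)-2-(2,4,6-trihydroxyphenyl)-3,4-dihydro-2H-chromene-5,7-diol F10 (any opened material recloses to the trans chroman on work-up). The free polyphenol is then formylated four times under Vilsmeier–Haack conditions, as is known for phloroglucinol itself, to give 24 with no deprotection after the aldehydes are in place.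

**Step 1.** With in situ generation of the parent ketene, dimerisation and acylammonium side reactions may outrun the cycloaddition. Fallback, from 1 to 4: dichloroketene (Cl3CCOCl, Zn(Cu), Et2O) adds to 1 to give 4,4-dichloro-3-ethoxycyclobut-2-en-1-one F11, which is dechlorinated with Zn, AcOH and TMEDA in EtOH to 4.

## Further compounds

F1 | step 12 | 3-ethoxybut-3-en-2-one | C=C(OCC)C(C)=O
F2 | step 12 | 1-diazo-3-ethoxybut-3-en-2-one | C=C(OCC)C(=O)C=[N+]=[N-]
F3 | step 4 | tert-butyl (3S)-3-[(4S)-4-benzyl-2-oxo-1,3-oxazolidine-3-carbonyl]-4-methylpentanoate | CC(C)(C)OC(=O)C[C@@H](C(C)C)C(=O)N1[C@@H](Cc2ccccc2)COC1=O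
F4 | step 4 | tert-butyl (3S)-3-(hydroxymethyl)-4-methylpentanoate | CC(C)(C)OC(=O)C[C@@H](C(C)C)CO
F5 | step 4 | (4S)-4-(propan-2-yl)oxolan-2-one | O=C1C[C@@H](C(C)C)CO1
F6 | step 4 | (3R,4R)-3-(2-methylprop-2-en-1-yl)-4-(propan-2-yl)oxolan-2-one (trans) | C=C(C)C[C@@H](C1=O)[C@@H](C(C)C)CO1
F7 | step 4 | (3S,4R)-3-(2-methylprop-2-en-1-yl)-4-(propan-2-yl)oxolan-2-one (cis) | C=C(C)C[C@H](C1=O)[C@@H](C(C)C)CO1
F8 | step 11 | [(4R,5S)-3-methoxy-5-(2-methylpropyl)-4-(propan-2-yl)hepta-1,6-diyne-1,7-diyl]bis(phenyliodonium) bis(4-methylbenzenesulfonate) | CC(C)C[C@H](C#C[I+]c1ccccc1)[C@@H](C(C)C)C(OC)C#C[I+]c1ccccc1.Cc1ccc(S(=O)(=O)[O-])cc1.Cc1ccc(S(=O)(=O)[O-])cc1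
F9 | step 11 | (4R,5S)-3-methoxy-5-(2-methylpropyl)-4-(propan-2-yl)hepta-1,6-diyne-1,7-diyl bis(4-methylbenzenesulfonate) | CC(C)C[C@H](C#COS(=O)(=O)c1ccc(C)cc1)[C@@H](C(C)C)C(OC)C#COS(=O)(=O)c1ccc(C)cc1
F0 | step 14 | none | none
F10 | step 15 | (2R,3R,4S)-4-(2-methylpropyl)-3-(propan-2-yl)-2-(2,4,6-trihydroxyphenyl)-3,4-dihydro-2H-chromene-5,7-diol | CC(C)C[C@@H]1c2c(O)cc(O)cc2O[C@@H](c2c(O)cc(O)cc2O)[C@@H]1C(C)C
F11 | step 1 | 4,4-dichloro-3-ethoxycyclobut-2-en-1-one | CCOC1=CC(=O)C1(Cl)Cl
A1 | alternative 1 | 5,7-dimethoxy-4-(2-methylpropyl)-3-(propan-2-yl)-2-(2,4,6-trimethoxyphenyl)-2H-chromene (racemic at C2) | CC(C)CC1=C(C(C)C)C(c2c(OC)cc(OC)cc2OC)Oc2cc(OC)cc(OC)c12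
A2 | alternative 1 | (1E)-5-methyl-2-(propan-2-yl)-1-(2,4,6-trimethoxyphenyl)hex-1-en-3-one | CC(C)CC(=O)/C(C(C)C)=C/c1c(OC)cc(OC)cc1OC
A3 | alternative 1 | 3,5-dimethoxybenzyne | COC1=CC(OC)=CC#C1
A4 | alternative 2 | (3R,4S)-4-(2-methylpropyl)-3-(propan-2-yl)-3,4-dihydro-2H-chromene-2,5,7-triol (anomeric mixture) | CC(C)C[C@@H]1c2c(O)cc(O)cc2OC(O)[C@@H]1C(C)C
A5 | alternative 2 | (2E)-5-methyl-2-(propan-2-yl)hex-2-enal | CC(C)C/C=C(/C=O)C(C)C
A6 | alternative 2 | benzene-1,3,5-triol (phloroglucinol) | Oc1cc(O)cc(O)c1
A7 | alternative 3 | (2R,3S,4S)-6,8-dibromo-5,7-dimethoxy-4-(2-methylpropyl)-3-(prop-1-en-2-yl)-2-(2,4,6-trimethoxyphenyl)-3,4-dihydro-2H-chromene | CC(C)C[C@@H]1c2c(OC)c(Br)c(OC)c(Br)c2O[C@@H](c2c(OC)cc(OC)cc2OC)[C@@H]1C(C)=C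
A8 | alternative 3 | 2,4-dibromo-6-[(4S)-2,6-dimethylhept-2-en-4-yl]-3,5-dimethoxyphenol | CC(C)C[C@@H](C=C(C)C)c1c(OC)c(Br)c(OC)c(Br)c1O
A9 | alternative 3 | 2,4,6-trimethoxybenzaldehyde | COc1cc(OC)c(C=O)c(OC)c1
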